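**Plan**

- Feature: in the central ring of the target, numbered C1(OH), C2(H), C3(OH), C4(4-hydroxybenzyl), C5(2-phenylethyl), C6(4-hydroxybenzyl), the C2–C5 axis is a mirror line and C2 is bonded to both oxygen-bearing carbons. C2 can therefore enter as a one-carbon double nucleophile between the two carboxyl carbons of a symmetric glutarate that supplies C1, C6, C5, C4 and C3.
- Retrosynthesis: the two aryl O–Me bonds are cut first, then one H2 is restored to the ring and a carboxyl is placed on C2. C1–C2 and C2–C3 are then cut together (acetate plus glutarate), followed by the two Cα–CH2Ar bonds and the C5–C4 and C5–C6 bonds, leading back to 3-phenylpropanal and two malonates.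
- Forward: the chain grows in both directions from the phenethyl-bearing carbon (steps 1–3). The only ring that has to be made, the central six-membered ring, closes in step 4. Ester removal, dehydrogenation to the arene and O-demethylation follow.
- Stereochemistry: the target has no stereocentre, so the sp3 centres of the intermediates are carried as diastereomer mixtures.

Key step: step 4

Remark: every sp3 stereocentre of the intermediates becomes sp2 in step 6, so no relative configuration is specified and the SMILES carry no stereodescriptors.

**Route**

Step 1
Reactants: 1 3-phenylpropanal; 2 dimethyl malonate (2.2 equiv)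
Product: 4 tetramethyl 2-(2-phenylethyl)propane-1,1,3,3-tetracarboxylate, via alkylidene malonate 3 (not isolated)
Conditions: piperidine (0.1 equiv), AcOH (0.1 equiv), toluene, reflux, Dean–Stark; then NaOMe (0.2 equiv), MeOH, 23 °C
Reagents that add atoms: none
Why: Knoevenagel condensation should give the alkylidene malonate 3, which accepts a second malonate in a Michael addition, the standard tandem entry from aliphatic aldehydes to 3-substituted glutarate precursors; the new carbon bears two identical arms and is not a stereocentre.

Step 2
Reactants: 4 tetramethyl 2-(2-phenylethyl)propane-1,1,3,3-tetracarboxylate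
Product: 5 dimethyl 3-(2-phenylethyl)pentanedioate
Conditions: LiCl (4 equiv), H2O (4 equiv), DMSO, 160 °C
Reagents that add atoms: none
Why: Double Krapcho dealkoxycarbonylation, in which chloride demethylates one ester of each monosubstituted malonate and the carboxylate loses CO2, is well established for converting such bis-malonate adducts into 3-substituted glutarates.

Step 3
Reactants: 5 dimethyl 3-(2-phenylethyl)pentanedioate; 6 4-methoxybenzyl bromide (2.2 equiv)
Product: 8 dimethyl 2,4-bis(4-methoxybenzyl)-3-(2-phenylethyl)pentanedioate (diastereomer mixture), via monobenzylated diester 7 (not isolated)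
Conditions: LiN(i-Pr)2 (1.1 equiv), THF, −78 °C; 6 (1.1 equiv), −78 → 0 °C; then again LiN(i-Pr)2 (1.1 equiv), −78 °C; 6 (1.1 equiv), −78 → 0 °C; aq. NH4Cl
Reagents that add atoms: none
Why: Kinetic lithium ester enolate alkylation with a reactive benzylic bromide is run twice in one flask; the second deprotonation should take the unhindered CH2 of 7 and not the benzylated CH, which places the aryl-methyl groups at C2 and C4, and all diastereomers are usable because these centres are later flattened.

Step 4
Reactants: 8 dimethyl 2,4-bis(4-methoxybenzyl)-3-(2-phenylethyl)pentanedioate; 9 tert-butyl acetate (1.5 equiv)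
Product: 11 tert-butyl 3,5-bis(4-methoxybenzyl)-2,6-dioxo-4-(2-phenylethyl)cyclohexane-1-carboxylate (diastereomer mixture; largely enolised), via open-chain keto diester 10 (not isolated)
Conditions: KOt-Bu (3 equiv), THF, 60 °C, 9 added over 8 h by syringe pump; then cold 1 M HCl
Reagents that add atoms: none
Why: Proposed new method: under KOt-Bu the acetate 9 is enolised in low stationary concentration, its enolate adds to one methyl ester of 8 and expels methoxide (crossed Claisen), the β-keto ester 10 is deprotonated at once, and this stabilised potassium enolate attacks the second methyl ester to close the ring (Dieckmann-type), after which the acidic tricarbonyl product is held as its enolate and drains the preceding equilibria. The closest known reaction types are the alkoxide-mediated double Claisen condensation of dialkyl phthalates with acetate esters to 2-alkoxycarbonylindane-1,3-diones, the crossed Claisen of tert-butyl acetate with methyl esters, and the base-induced cyclisation of 5-oxoalkanoates to cyclohexane-1,3-diones. The six-membered ring closes in a 6-exo-trig (enol-exo) mode, the attacked ester carbonyl lying outside the ring being formed. No stereocentre of consequence is set: C2 of 11 is enolised, and the three ring sp3 centres are inherited as a mixture that equilibrates at the two α-carbons under the alkoxide and disappears in step 6. The step needs one intermolecular and then one intramolecular C-acylation at the same acetate carbon, and must avoid a second acetate attacking the remaining ester, closure through oxygen and self-condensation of 9; slow addition keeps the acetate enolate dilute so that the unimolecular closure should win, O-acylation is reversed by methoxide, the tert-butyl ester is a poor electrophile, and closure from the γ-carbon of 10 would require a four-membered ring. The mirror symmetry of 8 makes its two esters equivalent, so no regiochemical choice arises.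

Step 5
Reactants: 11 tert-butyl 3,5-bis(4-methoxybenzyl)-2,6-dioxo-4-(2-phenylethyl)cyclohexane-1-carboxylate
Product: 13 4,6-bis(4-methoxybenzyl)-5-(2-phenylethyl)cyclohexane-1,3-dione (diastereomer mixture), via diketo acid 12 (not isolated)
Conditions: TsOH·H2O (0.1 equiv), toluene, 90 °C
Reagents that add atoms: none
Why: Acid-catalysed loss of 2-methylpropene from the tert-butyl ester should give the β,β'-diketo acid 12, which decarboxylates on heating through the usual cyclic transition state (standard dealkoxycarbonylation of tert-butyl β-keto esters).

Step 6
Reactants: 13 4,6-bis(4-methoxybenzyl)-5-(2-phenylethyl)cyclohexane-1,3-dione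
Product: 14 4,6-bis(4-methoxybenzyl)-5-(2-phenylethyl)benzene-1,3-diol
Conditions: 10% Pd/C (0.1 equiv Pd), triglyme, 200 °C, N2 sweep
Reagents that add atoms: none
Why: Palladium-on-carbon dehydrogenation of cyclohexane-1,3-diones (dihydroresorcinols) to resorcinols is a known transformation; loss of one H2 from the C4–C5 (or C5–C6) edge followed by enolisation should give the arene and erase all three sp3 centres.

Step 7
Reactants: 14 4,6-bis(4-methoxybenzyl)-5-(2-phenylethyl)benzene-1,3-diol
Product: 15 4,6-bis(4-hydroxybenzyl)-5-(2-phenylethyl)benzene-1,3-diol (target)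
Conditions: BBr3 (6 equiv), CH2Cl2, −78 → 23 °C; then H2O, 0 °C
Reagents that add atoms: none
Why: Lewis-acid cleavage of aryl methyl ethers with BBr3 (bromide attack on the O-methyl of the boron-complexed ether) should free both phenols, while the resorcinol hydroxyls form borates that hydrolyse on work-up and the diarylmethane links are left untouched.

**Compound list**

1 | 3-phenylpropanal | O=CCCc1ccccc1 | starting material
2 | dimethyl malonate | COC(=O)CC(=O)OC | starting material
3 | dimethyl 2-(3-phenylpropylidene)propanedioate (formed in step 1, not isolated) | COC(=O)C(=CCCc1ccccc1)C(=O)OC | intermediate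
4 | tetramethyl 2-(2-phenylethyl)propane-1,1,3,3-tetracarboxylate | COC(=O)C(C(=O)OC)C(CCc1ccccc1)C(C(=O)OC)C(=O)OC | intermediate
5 | dimethyl 3-(2-phenylethyl)pentanedioate | COC(=O)CC(CCc1ccccc1)CC(=O)OC | intermediate
6 | 4-methoxybenzyl bromide, 1-(bromomethyl)-4-methoxybenzene | COc1ccc(CBr)cc1 | starting material
7 | dimethyl 2-(4-methoxybenzyl)-3-(2-phenylethyl)pentanedioate (diastereomer mixture; formed in step 3, not isolated) | COC(=O)CC(CCc1ccccc1)C(Cc1ccc(OC)cc1)C(=O)OC | intermediate
8 | dimethyl 2,4-bis(4-methoxybenzyl)-3-(2-phenylethyl)pentanedioate (diastereomer mixture) | COC(=O)C(Cc1ccc(OC)cc1)C(CCc1ccccc1)C(Cc1ccc(OC)cc1)C(=O)OC | intermediate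
9 | tert-butyl acetate | CC(=O)OC(C)(C)C | starting material
10 | 1-tert-butyl 7-methyl 4,6-bis(4-methoxybenzyl)-3-oxo-5-(2-phenylethyl)heptanedioate (diastereomer mixture; formed in step 4 as its enolate, not isolated) | CC(C)(C)OC(=O)CC(=O)C(Cc1ccc(OC)cc1)C(CCc1ccccc1)C(Cc1ccc(OC)cc1)C(=O)OC | intermediate
11 | tert-butyl 3,5-bis(4-methoxybenzyl)-2,6-dioxo-4-(2-phenylethyl)cyclohexane-1-carboxylate (diastereomer mixture) | CC(C)(C)OC(=O)C1C(=O)C(Cc2ccc(OC)cc2)C(CCc2ccccc2)C(Cc2ccc(OC)cc2)C1=O | intermediate
12 | 3,5-bis(4-methoxybenzyl)-2,6-dioxo-4-(2-phenylethyl)cyclohexane-1-carboxylic acid (formed in step 5, not isolated) | OC(=O)C1C(=O)C(Cc2ccc(OC)cc2)C(CCc2ccccc2)C(Cc2ccc(OC)cc2)C1=O | intermediate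
13 | 4,6-bis(4-methoxybenzyl)-5-(2-phenylethyl)cyclohexane-1,3-dione (diastereomer mixture) | O=C1CC(=O)C(Cc2ccc(OC)cc2)C(CCc2ccccc2)C1Cc1ccc(OC)cc1 | intermediate
14 | 4,6-bis(4-methoxybenzyl)-5-(2-phenylethyl)benzene-1,3-diol | COc1ccc(Cc2c(O)cc(O)c(Cc3ccc(OC)cc3)c2CCc2ccccc2)cc1 | intermediate
15 | 4,6-bis(4-hydroxybenzyl)-5-(2-phenylethyl)benzene-1,3-diol | Oc1ccc(Cc2c(O)cc(O)c(Cc3ccc(O)cc3)c2CCc2ccccc2)cc1 | target

**Count and risks**

Total step count: 7. Longest linear sequence: 7 steps (1 to 15).

Steps most likely to fail:

1. Step 4 (proposed new method). A second acetate enolate may acylate the remaining ester before the ring closes, or the closure by the stabilised enolate onto the hindered α-branched ester may stall at the open-chain stage. The fallback sets out from 8 and makes the two C–C bonds in separate, known operations. About one equivalent of the preformed lithium enolate of 9 (LiN(i-Pr)2, THF, −78 °C, cold AcOH quench) should convert 8 by crossed Claisen condensation into the open-chain keto diester 10, now isolated, with unreacted 8 recovered and recycled. TFA in CH2Cl2 with Et3SiH as cation scavenger then cleaves the tert-butyl ester, and the β-keto acid loses CO2 to give methyl 2,4-bis(4-methoxybenzyl)-5-oxo-3-(2-phenylethyl)hexanoate F1. KOt-Bu in THF closes the ring through the more nucleophilic methyl-ketone enolate, the standard cyclisation of 5-oxoalkanoates to cyclohexane-1,3-diones. This gives dione 13, where the route is rejoined, and step 5 is then not needed.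

2. Step 6. Dehydrogenation over palladium may be slow at the crowded, fully substituted C4–C5–C6 edge, and hydrogen transfer at 200 °C may cause partial loss of a ring oxygen. The fallback sets out from 13 and replaces the catalytic dehydrogenation by a regiodefined enolate oxidation. MeOH with HC(OMe)3 and catalytic TsOH should give the vinylogous ester 3-methoxy-4,6-bis(4-methoxybenzyl)-5-(2-phenylethyl)cyclohex-2-en-1-one F2, a single constitutional isomer because of the symmetry of 13. Kinetic α'-deprotonation with LiN(i-Pr)2 at −78 °C and trapping with PhSeBr should give 3-methoxy-4,6-bis(4-methoxybenzyl)-5-(2-phenylethyl)-6-(phenylselanyl)cyclohex-2-en-1-one F3. Oxidation with H2O2 and pyridine in CH2Cl2 triggers selenoxide syn-elimination; either direction of elimination leads, after tautomerisation, to 3-methoxy-4,6-bis(4-methoxybenzyl)-5-(2-phenylethyl)phenol F4. BBr3 under the conditions of step 7 then cleaves all three methyl ethers, and the route is rejoined at the target 15.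

3. Step 3. Incomplete second enolisation, proton exchange between enolates or ester-enolate self-condensation may give mixtures of under- and over-benzylated diesters. The fallback sets out from 4 and moves the benzylation to the malonate stage, where the C–H bonds are acidic enough for NaH and no ester enolate is involved. NaH (2.2 equiv) and 6 in DMF at 0 → 23 °C should give tetramethyl 1,3-bis(4-methoxybenzyl)-2-(2-phenylethyl)propane-1,1,3,3-tetracarboxylate F5. Double Krapcho dealkoxycarbonylation (LiCl, H2O, DMSO, 160 °C) then gives 8, where the route is rejoined; compound 5 is bypassed.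

Further compounds
F1 | step 4 | methyl 2,4-bis(4-methoxybenzyl)-5-oxo-3-(2-phenylethyl)hexanoate | COC(=O)C(Cc1ccc(OC)cc1)C(CCc1ccccc1)C(Cc1ccc(OC)cc1)C(C)=O
F2 | step 6 | 3-methoxy-4,6-bis(4-methoxybenzyl)-5-(2-phenylethyl)cyclohex-2-en-1-one | COC1=CC(=O)C(Cc2ccc(OC)cc2)C(CCc2ccccc2)C1Cc1ccc(OC)cc1
F3 | step 6 | 3-methoxy-4,6-bis(4-methoxybenzyl)-5-(2-phenylethyl)-6-(phenylselanyl)cyclohex-2-en-1-one | COC1=CC(=O)C(Cc2ccc(OC)cc2)([Se]c2ccccc2)C(CCc2ccccc2)C1Cc1ccc(OC)cc1
F4 | step 6 | 3-methoxy-4,6-bis(4-methoxybenzyl)-5-(2-phenylethyl)phenol | COc1cc(O)c(Cc2ccc(OC)cc2)c(CCc2ccccc2)c1Cc1ccc(OC)cc1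
F5 | step 3 | tetramethyl 1,3-bis(4-methoxybenzyl)-2-(2-phenylethyl)propane-1,1,3,3-tetracarboxylate | COC(=O)C(Cc1ccc(OC)cc1)(C(=O)OC)C(CCc1ccccc1)C(Cc1ccc(OC)cc1)(C(=O)OC)C(=O)OC
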